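**Retrosynthetic overview** (labdane numbering: ring A = C1–C5, C10; ring B = C5–C10; C17 on C8, C18/C19 on C4, C20 on C10)
1. Late disconnections: C8=C17 (methylenation of an 8‑ketone), C20–OAc, C12–C13 (B‑alkyl Suzuki coupling brings in the butenolide), C4–C18 (enolate methylation of a C4 ester).
2. Core: C5–C10 by 6‑exo cyclisation of a C10 radical onto an alkylidene malonate (C5=C4), then C3–C4 by malonate alkylation in the same pot; a monocyclic tetrahydrofuran becomes the tricycle.
3. Enabling feature: C20 is axial on the β face of ring B and 1,3 to C8. With C8 as a carbinol and C20 at aldehyde level they close a temporary five‑membered lactol ether C8–O–C20–C10–C9, so C10 is a ring radical and C5 can only add on the face that makes C20 axial.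
4. Stereochemistry is relayed from one catalyst‑set carbinol centre (C8): anti cuprate addition sets C9, the key step sets C10 and C5, α‑face methylation sets C4; C8 is then erased as ketone/methylene.
5. Ring order: butenolide‑derived lactone/lactol (temporary) → ring B → ring A (one pot) → side‑chain butenolide.

Key step: step 8

Assumption: the acetal/lactol carbon C20 (14–16, 18–21, 23–25, F8–F11), C4 of 21 and F6, and the S‑bearing carbon of F10 are inconsequential epimeric mixtures and are left undefined in the SMILES; the C10 configuration drawn for 9, 12, 14–16 and 18 is the expected one and is erased in step 8. (TBS = tert‑butyldimethylsilyl.)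

Step 1
Reactants: 1 4-[(tert-butyldimethylsilyl)oxy]butanal; 2 methyl propiolate
Product: 3 methyl (4S)-7-[(tert-butyldimethylsilyl)oxy]-4-hydroxyhept-2-ynoate
Conditions: ProPhenol ligand (10 mol %, enantiomer that delivers the S alcohol), Me2Zn, PhMe, 0 °C
Reagents that add atoms: methyl propiolate (2), C#CC(=O)OC
Why: Zinc–ProPhenol‑catalysed enantioselective alkynylation of an aliphatic aldehyde with a zinc propiolate is a known reaction type, and the chiral dinuclear zinc pocket differentiates the aldehyde faces to set C8 as S, the only catalyst‑set stereocentre of the route.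

Step 2
Reactants: 3 methyl (4S)-7-[(tert-butyldimethylsilyl)oxy]-4-hydroxyhept-2-ynoate
Product: 5 (5S)-5-{3-[(tert-butyldimethylsilyl)oxy]propyl}furan-2(5H)-one, via Z-hydroxy enoate 4 (not isolated)
Conditions: H2 (1 atm), Lindlar Pd, quinoline, EtOAc, rt; then PPTS (cat.), CH2Cl2, rt
Reagents that add atoms: none
Why: Lindlar semi‑hydrogenation should give the Z‑enoate, whose cis geometry lets the hydroxyl lactonise onto the ester to the butenolide without touching C8 or the silyl ether.

Step 3
Reactants: 5 (5S)-5-{3-[(tert-butyldimethylsilyl)oxy]propyl}furan-2(5H)-one; 6 vinylmagnesium bromide; 7 phenylselenenyl bromide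
Product: 9 (3R,4S,5S)-5-{3-[(tert-butyldimethylsilyl)oxy]propyl}-3-(phenylselanyl)-4-vinyldihydrofuran-2(3H)-one, via bromomagnesium lactone enolate 8 (not isolated)
Conditions: 6, CuBr·SMe2 (10 mol %), THF, −78 °C; then 7, −78 → −40 °C
Reagents that add atoms: vinylmagnesium bromide (6), C=C[Mg]Br; phenylselenenyl bromide (7), Br[Se]c1ccccc1
Why: Copper‑catalysed conjugate addition of a vinyl Grignard reagent to a γ‑substituted butenolide should occur anti to the C8 substituent (this sets C9, vinyl trans to the C7 chain), and electrophilic α‑selenenylation of the enolate in situ installs the future radical leaving group on C10.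

Step 4
Reactants: 9 (3R,4S,5S)-5-{3-[(tert-butyldimethylsilyl)oxy]propyl}-3-(phenylselanyl)-4-vinyldihydrofuran-2(3H)-one; 10 1-chloro-3-iodopropane
Product: 12 (3S,4S,5S)-5-{3-[(tert-butyldimethylsilyl)oxy]propyl}-3-(3-chloropropyl)-3-(phenylselanyl)-4-vinyldihydrofuran-2(3H)-one, via lithium enolate 11 (not isolated)
Conditions: LiHMDS, THF–DMPU, −78 °C; then 10, −78 → −20 °C
Reagents that add atoms: 1-chloro-3-iodopropane (10), ClCCCI
Why: Alkylation of the α‑selanyl lactone enolate at the more reactive C–I end of the dihalide should build the quaternary C10 with the C1–C3 arm and keep the chloride as the later leaving group; the configuration at C10 is irrelevant because it becomes a radical.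

Step 5
Reactants: 12 (3S,4S,5S)-5-{3-[(tert-butyldimethylsilyl)oxy]propyl}-3-(3-chloropropyl)-3-(phenylselanyl)-4-vinyldihydrofuran-2(3H)-one; 13 methanol
Product: 15 3-[(2S,3S,4S)-4-(3-chloropropyl)-5-methoxy-4-(phenylselanyl)-3-vinyloxolan-2-yl]propan-1-ol, via lactol 14 (not isolated)
Conditions: DIBAL-H, CH2Cl2, −78 °C (Rochelle salt work-up); then MeOH, CSA (cat.), rt
Reagents that add atoms: methanol (13), CO
Why: DIBAL‑H half‑reduction of the lactone and Fischer‑type acetalisation in acidic methanol should give the 2‑methoxyoxolane (C20 at aldehyde level, so the C10 radical will be nucleophilic), the same acid cleaving the primary TBS ether while the large excess of methanol outcompetes internal acetal formation.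

Step 6
Reactants: 15 3-[(2S,3S,4S)-4-(3-chloropropyl)-5-methoxy-4-(phenylselanyl)-3-vinyloxolan-2-yl]propan-1-ol
Product: 16 3-[(2S,3S,4S)-4-(3-chloropropyl)-5-methoxy-4-(phenylselanyl)-3-vinyloxolan-2-yl]propanal
Conditions: SO3·pyridine, DMSO, iPr2NEt, CH2Cl2, 0 °C
Reagents that add atoms: none
Why: Parikh–Doering oxidation should convert the primary alcohol into the aldehyde under non‑acidic conditions that tolerate the acetal, the selenide and the alkyl chloride.

Step 7
Reactants: 16 3-[(2S,3S,4S)-4-(3-chloropropyl)-5-methoxy-4-(phenylselanyl)-3-vinyloxolan-2-yl]propanal; 17 dimethyl malonate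
Product: 18 dimethyl 2-{3-[(2S,3S,4S)-4-(3-chloropropyl)-5-methoxy-4-(phenylselanyl)-3-vinyloxolan-2-yl]propylidene}malonate
Conditions: 17, piperidine (cat.), AcOH (cat.), 4 Å MS, PhH, rt
Reagents that add atoms: dimethyl malonate (17), COC(=O)CC(=O)OC
Why: Knoevenagel condensation of the aliphatic aldehyde with dimethyl malonate should give the alkylidene malonate, a doubly activated radical acceptor that places C4 and the future C19 ester carbon on C5.

Step 8
Reactants: 18 dimethyl 2-{3-[(2S,3S,4S)-4-(3-chloropropyl)-5-methoxy-4-(phenylselanyl)-3-vinyloxolan-2-yl]propylidene}malonate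
Product: 20 tricyclic acetal diester (trans-decalin with β-face C8–O–C20(OMe) bridge; C4(CO2Me)2; 9β-vinyl; 5α-H), via bicyclic malonate 19 (not isolated)
Conditions: Bu3SnH (slow addition), AIBN (cat.), PhH, 80 °C; then DMF, Cs2CO3, NaI (cat.), 60 °C
Reagents that add atoms: none
Why: Bu3Sn• abstracts the phenylselanyl group from C10 to give a tertiary, nucleophilic alkyl radical that adds to C5, the β‑carbon of the alkylidene malonate; the malonyl radical is reduced by Bu3SnH to 19, and after Cs2CO3/NaI/DMF is added the malonate anion displaces the C3 chloride. The closest known reaction types are the Giese‑type tin hydride cyclisation of alkyl radicals onto alkylidene malonates and the intramolecular alkylation of malonates, run here as a one‑pot Michael‑initiated‑ring‑closure pattern with a radical first stage. Ring B closes 6‑exo‑trig through a chair transition state and, because C8 and C10 both belong to the oxolane, becomes a 6‑oxabicyclo[3.2.1]octane; ring A closes 6‑exo‑tet. At C10 the new bond can only form on the oxolane face that carries the C7 chain, so the C8 stereocentre fixes C20 axial (β) and the C1 arm equatorial; at C5 the bulky malonate terminus should take the equatorial position of the chair, away from C9–H, which gives 5α‑H and hence the trans ring fusion when ring A closes. The step needs exo cyclisation to outrun hydrogen transfer to the C10 radical, 1,5‑hydrogen shift from C6 and reversible 3‑exo attack on the neighbouring vinyl group; the doubly activated acceptor and slow addition of Bu3SnH should secure this, and the primary chloride is inert to tin radicals until the base is added.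

Step 9
Reactants: 20 tricyclic acetal diester
Product: 21 methyl 8β,20-epoxy-20-methoxy-13,14,15,16,17,18-hexanorlabd-11-en-19-oate (C4 epimers)
Conditions: LiCl, H2O, DMSO, 150 °C
Reagents that add atoms: none
Why: Krapcho dealkoxycarbonylation should remove one of the geminal esters under neutral conditions that leave the acetal and the vinyl group intact; the C4 epimers converge in the next step.

Step 10
Reactants: 21 methyl 8β,20-epoxy-20-methoxy-13,14,15,16,17,18-hexanorlabd-11-en-19-oate; 22 iodomethane
Product: 24 methyl 8β,20-epoxy-20-methoxy-13,14,15,16,17-pentanorlabd-11-en-19-oate (4α-Me), via lithium ester enolate 23 (not isolated)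
Conditions: LDA, THF–DMPU, −78 → −40 °C; then MeI
Reagents that add atoms: iodomethane (22), CI
Why: In this ester enolate alkylation iodomethane should approach the exocyclic C4 enolate from the α face, opposite the axial C20 bridge on C10, giving 4α‑methyl/4β‑CO2Me, the usual outcome for 4‑carboalkoxy trans‑decalins with an axial C10 substituent.

Step 11
Reactants: 24 methyl 8β,20-epoxy-20-methoxy-13,14,15,16,17-pentanorlabd-11-en-19-oate
Product: 26 methyl 8β,20-dihydroxy-13,14,15,16,17-pentanorlabd-11-en-19-oate, via lactol 25 (not isolated)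
Conditions: 1 M HCl, THF, 40 °C; neutralise; then NaBH4, MeOH, 0 °C → rt
Reagents that add atoms: water, O
Why: Acid hydrolysis of the bridged methyl acetal should give the lactol, which sodium borohydride reduces through its hydroxy‑aldehyde form to the C8/C20 diol while the hindered C19 methyl ester is untouched.

Step 12
Reactants: 26 methyl 8β,20-dihydroxy-13,14,15,16,17-pentanorlabd-11-en-19-oate; 27 3-bromofuran-2(5H)-one
Product: 29 methyl 8β,20-dihydroxy-17-norlabd-13-en-16,15-olid-19-oate, via B-alkyl-9-BBN adduct 28 (not isolated)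
Conditions: 9-BBN (excess, the hydroxyls take up reagent), THF, rt; then 27, PdCl2(dppf) (cat.), AsPh3 (cat.), Cs2CO3, DMF–H2O, rt
Reagents that add atoms: 3-bromofuran-2(5H)-one (27), O=C1OCC=C1Br
Why: Anti‑Markovnikov hydroboration of the only alkene and B‑alkyl Suzuki–Miyaura coupling with the α‑bromo butenolide (an α‑halo enone‑type partner) should join C12 to C13 and deliver the complete side chain.

Step 13
Reactants: 29 methyl 8β,20-dihydroxy-17-norlabd-13-en-16,15-olid-19-oate; 30 acetic anhydride
Product: 31 methyl 20-acetoxy-8β-hydroxy-17-norlabd-13-en-16,15-olid-19-oate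
Conditions: Ac2O (1.1 equiv), pyridine, CH2Cl2, 0 °C
Reagents that add atoms: acetic anhydride (30), CC(=O)OC(C)=O
Why: In this chemoselective acylation the primary C20 hydroxyl should react faster than the axial secondary C8 hydroxyl flanked by C9, giving the C20 acetate.

Step 14
Reactants: 31 methyl 20-acetoxy-8β-hydroxy-17-norlabd-13-en-16,15-olid-19-oate
Product: 32 methyl 20-acetoxy-8-oxo-17-norlabd-13-en-16,15-olid-19-oate
Conditions: Dess–Martin periodinane, NaHCO3, CH2Cl2, rt
Reagents that add atoms: none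
Why: Dess–Martin oxidation of the remaining secondary alcohol should give the C8 ketone under buffered conditions, and C9 already carries its side chain in the equatorial, thermodynamically favoured orientation.

Step 15
Reactants: 32 methyl 20-acetoxy-8-oxo-17-norlabd-13-en-16,15-olid-19-oate; 33 dibromomethane
Product: 34 methyl (4S,5R,9S,10S)-20-acetoxylabda-8(17),13-dien-16,15-olid-19-oate (target)
Conditions: Zn, CH2Br2, TiCl4, THF–CH2Cl2, 0 °C → rt
Reagents that add atoms: dibromomethane (33), BrCBr
Why: Lombardo methylenation with the non‑basic Zn/CH2Br2/TiCl4 reagent should convert the hindered C8 ketone into the exocyclic methylene without attacking the acetate, the methyl ester or the butenolide and without epimerising C9.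

**Compound list**
1 | 4-[(tert-butyldimethylsilyl)oxy]butanal | O=CCCCO[Si](C)(C)C(C)(C)C | starting material
2 | methyl propiolate | C#CC(=O)OC | starting material
3 | methyl (4S)-7-[(tert-butyldimethylsilyl)oxy]-4-hydroxyhept-2-ynoate | COC(=O)C#C[C@@H](O)CCCO[Si](C)(C)C(C)(C)C | intermediate
4 | methyl (2Z,4S)-7-[(tert-butyldimethylsilyl)oxy]-4-hydroxyhept-2-enoate | COC(=O)/C=C\[C@@H](O)CCCO[Si](C)(C)C(C)(C)C | intermediate
5 | (5S)-5-{3-[(tert-butyldimethylsilyl)oxy]propyl}furan-2(5H)-one | O=C1C=C[C@H](CCCO[Si](C)(C)C(C)(C)C)O1 | intermediate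
6 | vinylmagnesium bromide | C=C[Mg]Br | starting material
7 | phenylselenenyl bromide | Br[Se]c1ccccc1 | starting material
8 | bromomagnesium enolate of the (4S,5S)-4-vinyl lactone | Br[Mg]OC1=C[C@@H](C=C)[C@H](CCCO[Si](C)(C)C(C)(C)C)O1 | intermediate
9 | (3R,4S,5S)-5-{3-[(tert-butyldimethylsilyl)oxy]propyl}-3-(phenylselanyl)-4-vinyldihydrofuran-2(3H)-one | O=C1O[C@@H](CCCO[Si](C)(C)C(C)(C)C)[C@H](C=C)[C@H]1[Se]c1ccccc1 | intermediate
10 | 1-chloro-3-iodopropane | ClCCCI | starting material
11 | lithium enolate of 9 | [Li]OC1=C([Se]c2ccccc2)[C@@H](C=C)[C@H](CCCO[Si](C)(C)C(C)(C)C)O1 | intermediate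
12 | (3S,4S,5S)-5-{3-[(tert-butyldimethylsilyl)oxy]propyl}-3-(3-chloropropyl)-3-(phenylselanyl)-4-vinyldihydrofuran-2(3H)-one | O=C1O[C@@H](CCCO[Si](C)(C)C(C)(C)C)[C@H](C=C)[C@]1(CCCCl)[Se]c1ccccc1 | intermediate
13 | methanol | CO | starting material
14 | lactol of 12: (3S,4S,5S)-5-{3-[(tert-butyldimethylsilyl)oxy]propyl}-3-(3-chloropropyl)-3-(phenylselanyl)-4-vinyloxolan-2-ol | OC1O[C@@H](CCCO[Si](C)(C)C(C)(C)C)[C@H](C=C)[C@]1(CCCCl)[Se]c1ccccc1 | intermediate
15 | 3-[(2S,3S,4S)-4-(3-chloropropyl)-5-methoxy-4-(phenylselanyl)-3-vinyloxolan-2-yl]propan-1-ol | COC1O[C@@H](CCCO)[C@H](C=C)[C@]1(CCCCl)[Se]c1ccccc1 | intermediate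
16 | 3-[(2S,3S,4S)-4-(3-chloropropyl)-5-methoxy-4-(phenylselanyl)-3-vinyloxolan-2-yl]propanal | COC1O[C@@H](CCC=O)[C@H](C=C)[C@]1(CCCCl)[Se]c1ccccc1 | intermediate
17 | dimethyl malonate | COC(=O)CC(=O)OC | starting material
18 | dimethyl 2-{3-[(2S,3S,4S)-4-(3-chloropropyl)-5-methoxy-4-(phenylselanyl)-3-vinyloxolan-2-yl]propylidene}malonate | COC1O[C@@H](CCC=C(C(=O)OC)C(=O)OC)[C@H](C=C)[C@]1(CCCCl)[Se]c1ccccc1 | intermediate
19 | bicyclic malonate: 6-oxabicyclo[3.2.1]octane (ring B plus C8–O–C20(OMe) bridge) with C10 3-chloropropyl, equatorial CH(CO2Me)2 on C5 (5α-H), 9β-vinyl | COC1O[C@H]2CC[C@@H](C(C(=O)OC)C(=O)OC)[C@]1(CCCCl)[C@H]2C=C | intermediate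
20 | tricyclic acetal diester: trans-decalin with β-face C8–O–C20(OMe) bridge, C4(CO2Me)2, 9β-vinyl, 5α-H | COC1O[C@H]2CC[C@@H]3[C@]1(CCCC3(C(=O)OC)C(=O)OC)[C@H]2C=C | intermediate
21 | methyl 8β,20-epoxy-20-methoxy-13,14,15,16,17,18-hexanorlabd-11-en-19-oate (C4 epimers) | COC1O[C@H]2CC[C@@H]3[C@]1(CCCC3C(=O)OC)[C@H]2C=C | intermediate
22 | iodomethane | CI | starting material
23 | lithium ester enolate of 21 | COC1O[C@H]2CC[C@@H]3[C@]1(CCCC3=C(O[Li])OC)[C@H]2C=C | intermediate
24 | methyl 8β,20-epoxy-20-methoxy-13,14,15,16,17-pentanorlabd-11-en-19-oate (4α-Me, 4β-CO2Me) | COC1O[C@H]2CC[C@@H]3[C@]1(CCC[C@]3(C)C(=O)OC)[C@H]2C=C | intermediate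
25 | lactol: methyl 8β,20-epoxy-20-hydroxy-13,14,15,16,17-pentanorlabd-11-en-19-oate | OC1O[C@H]2CC[C@@H]3[C@]1(CCC[C@]3(C)C(=O)OC)[C@H]2C=C | intermediate
26 | methyl 8β,20-dihydroxy-13,14,15,16,17-pentanorlabd-11-en-19-oate | O[C@H]1CC[C@@H]2[C@](CO)(CCC[C@]2(C)C(=O)OC)[C@H]1C=C | intermediate
27 | 3-bromofuran-2(5H)-one | O=C1OCC=C1Br | starting material
28 | B-alkyl-9-BBN adduct of 26 (boron on C12; drawn with free hydroxyls) | O[C@H]1CC[C@@H]2[C@](CO)(CCC[C@]2(C)C(=O)OC)[C@H]1CCB1C2CCCC1CCC2 | intermediate
29 | methyl 8β,20-dihydroxy-17-norlabd-13-en-16,15-olid-19-oate | O[C@H]1CC[C@@H]2[C@](CO)(CCC[C@]2(C)C(=O)OC)[C@H]1CCC1=CCOC1=O | intermediate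
30 | acetic anhydride | CC(=O)OC(C)=O | starting material
31 | methyl 20-acetoxy-8β-hydroxy-17-norlabd-13-en-16,15-olid-19-oate | O[C@H]1CC[C@@H]2[C@](COC(C)=O)(CCC[C@]2(C)C(=O)OC)[C@H]1CCC1=CCOC1=O | intermediate
32 | methyl 20-acetoxy-8-oxo-17-norlabd-13-en-16,15-olid-19-oate | O=C1CC[C@@H]2[C@](COC(C)=O)(CCC[C@]2(C)C(=O)OC)[C@H]1CCC1=CCOC1=O | intermediate
33 | dibromomethane | BrCBr | starting material
34 | methyl (4S,5R,9S,10S)-20-acetoxylabda-8(17),13-dien-16,15-olid-19-oate | C=C1CC[C@@H]2[C@](COC(C)=O)(CCC[C@]2(C)C(=O)OC)[C@H]1CCC1=CCOC1=O | target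

**Step count and risks**
Total steps: 15. Longest linear sequence: 15 (from 1).

Steps most likely to fail:

1. Step 8 (key step). The C10 radical may take up hydrogen or undergo 1,5‑hydrogen shift before it cyclises, or the malonate terminus may not discriminate well between equatorial and axial at C5, which would erode the trans ring fusion. Fallback, from 5 back to 25: the C5–C10 bond is made by a polar Michael‑initiated ring closure at the lactone level. Butenolide 5 takes up vinylmagnesium bromide (CuBr·SMe2) to give the trans‑4‑vinyl lactone F1. LDA and 1‑chloro‑3‑iodopropane give the α‑(3‑chloropropyl) lactone F2. TBAF gives the primary alcohol F3, Parikh–Doering oxidation the aldehyde F4, and Wittig olefination with methyl (triphenylphosphoranylidene)acetate the E‑enoate F5. LiHMDS (THF–DMPU, −78 °C → rt) forms the lactone enolate at C10, which adds to C5 of the enoate in the same bridged 6‑exo mode; the resulting ester enolate closes ring A on the chloride to give the tricyclic lactone ester F6. LDA/MeI methylates C4 from the α face to give the bridged lactone F7, and DIBAL‑H at −78 °C reduces it to lactol 25, where the borohydride stage of step 11 takes over.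

2. Step 12. Protodeboronation, β‑hydride elimination of the alkylpalladium species or base‑induced decomposition of the bromobutenolide may prevent the coupling. Fallback, from 24 back to 29: the butenolide is built by enolate alkylation and sulfoxide elimination. Acetal 24 is hydroborated and oxidised (9‑BBN; NaBO3) to the primary alcohol F8 and converted (I2, PPh3, imidazole) to the iodide F9. F9 alkylates the lithium enolate of 3‑(phenylsulfanyl)dihydrofuran‑2(3H)‑one to give the α‑phenylsulfanyl lactone F10. Oxidation to the sulfoxide (mCPBA, −78 °C) and thermal syn‑elimination (PhMe, 110 °C, CaCO3) give the butenolide acetal F11. The hydrolysis/NaBH4 conditions of step 11 then convert F11 into diol 29.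

3. Step 15. Conversion of the hindered C8 ketone may stall, or the Lewis‑acidic reagent may cleave the acetate or open the butenolide. Fallback, from 26 back to 34: the methylene is installed before the butenolide. Diol 26 is acetylated selectively at C20 to the mono‑acetate F12 and oxidised (Dess–Martin) to the keto acetate F13. Wittig methylenation (Ph3P=CH2, then Ac2O/pyridine to restore any cleaved acetate) gives the diene F14. Disiamylborane, which distinguishes the monosubstituted vinyl group from the hindered 1,1‑disubstituted C8 methylene, followed by NaBO3 gives the primary alcohol F15. Iodination (I2, PPh3, imidazole) gives the iodide F16, and zinc insertion followed by Negishi coupling with 27 [Pd(PPh3)4] gives target 34.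

**Further compounds**
F1 | step 8 | (4S,5S)-5-{3-[(tert-butyldimethylsilyl)oxy]propyl}-4-vinyldihydrofuran-2(3H)-one | O=C1C[C@@H](C=C)[C@H](CCCO[Si](C)(C)C(C)(C)C)O1
F2 | step 8 | (3R,4R,5S)-5-{3-[(tert-butyldimethylsilyl)oxy]propyl}-3-(3-chloropropyl)-4-vinyldihydrofuran-2(3H)-one | O=C1O[C@@H](CCCO[Si](C)(C)C(C)(C)C)[C@H](C=C)[C@H]1CCCCl
F3 | step 8 | (3R,4R,5S)-3-(3-chloropropyl)-5-(3-hydroxypropyl)-4-vinyldihydrofuran-2(3H)-one | O=C1O[C@@H](CCCO)[C@H](C=C)[C@H]1CCCCl
F4 | step 8 | 3-[(2S,3R,4R)-4-(3-chloropropyl)-5-oxo-3-vinyloxolan-2-yl]propanal | O=C1O[C@@H](CCC=O)[C@H](C=C)[C@H]1CCCCl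
F5 | step 8 | methyl (2E)-5-[(2S,3R,4R)-4-(3-chloropropyl)-5-oxo-3-vinyloxolan-2-yl]pent-2-enoate | O=C1O[C@@H](CC/C=C/C(=O)OC)[C@H](C=C)[C@H]1CCCCl
F6 | step 8 | methyl 20-oxo-8β,20-epoxy-13,14,15,16,17,18-hexanorlabd-11-en-19-oate (bridged lactone, C4 epimers) | O=C1O[C@H]2CC[C@@H]3[C@]1(CCCC3C(=O)OC)[C@H]2C=C
F7 | step 8 | methyl 20-oxo-8β,20-epoxy-13,14,15,16,17-pentanorlabd-11-en-19-oate (bridged lactone, 4α-Me) | O=C1O[C@H]2CC[C@@H]3[C@]1(CCC[C@]3(C)C(=O)OC)[C@H]2C=C
F8 | step 12 | methyl 8β,20-epoxy-12-hydroxy-20-methoxy-13,14,15,16,17-pentanorlabdan-19-oate | COC1O[C@H]2CC[C@@H]3[C@]1(CCC[C@]3(C)C(=O)OC)[C@H]2CCO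
F9 | step 12 | methyl 8β,20-epoxy-12-iodo-20-methoxy-13,14,15,16,17-pentanorlabdan-19-oate | COC1O[C@H]2CC[C@@H]3[C@]1(CCC[C@]3(C)C(=O)OC)[C@H]2CCI
F10 | step 12 | methyl 8β,20-epoxy-20-methoxy-13-(phenylsulfanyl)-17-norlabdan-16,15-olid-19-oate | COC1O[C@H]2CC[C@@H]3[C@]1(CCC[C@]3(C)C(=O)OC)[C@H]2CCC1(Sc2ccccc2)CCOC1=O
F11 | step 12 | methyl 8β,20-epoxy-20-methoxy-17-norlabd-13-en-16,15-olid-19-oate | COC1O[C@H]2CC[C@@H]3[C@]1(CCC[C@]3(C)C(=O)OC)[C@H]2CCC1=CCOC1=O
F12 | step 15 | methyl 20-acetoxy-8β-hydroxy-13,14,15,16,17-pentanorlabd-11-en-19-oate | O[C@H]1CC[C@@H]2[C@](COC(C)=O)(CCC[C@]2(C)C(=O)OC)[C@H]1C=C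
F13 | step 15 | methyl 20-acetoxy-8-oxo-13,14,15,16,17-pentanorlabd-11-en-19-oate | O=C1CC[C@@H]2[C@](COC(C)=O)(CCC[C@]2(C)C(=O)OC)[C@H]1C=C
F14 | step 15 | methyl 20-acetoxy-13,14,15,16-tetranorlabda-8(17),11-dien-19-oate | C=C1CC[C@@H]2[C@](COC(C)=O)(CCC[C@]2(C)C(=O)OC)[C@H]1C=C
F15 | step 15 | methyl 20-acetoxy-12-hydroxy-13,14,15,16-tetranorlabd-8(17)-en-19-oate | C=C1CC[C@@H]2[C@](COC(C)=O)(CCC[C@]2(C)C(=O)OC)[C@H]1CCO
F16 | step 15 | methyl 20-acetoxy-12-iodo-13,14,15,16-tetranorlabd-8(17)-en-19-oate | C=C1CC[C@@H]2[C@](COC(C)=O)(CCC[C@]2(C)C(=O)OC)[C@H]1CCI
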